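The cyclohexenone ring of the target (C4a, C5, C6, C7, C8, C8a of the 1H-isochromen-8-one core) is read as a cyclobutanone, C8(=O)–C7(Me)(OCOAr)–C6H(O)–C5H2, into whose strained C8–C5 bond the two sp carbons of an alkyne (future C8a and C4a) have been inserted. One nickel-catalysed C–C activation/[4+2] annulation of an enantiopure 2-acyloxy-3-silyloxy-2-methylcyclobutanone with a silyl-capped penta-2,4-diynyl ether therefore forms C8–C8a and C5–C4a at once. It also installs both pyran precursors (CH2O at C8a, alkyne at C4a), with the ester and both stereocentres already in place. Sonogashira coupling and a gold-catalysed 6-endo hydroalkoxylation then close the pyran ring.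

Key step: step 9

Assumption: 4-hydroxy-2-methoxy-6-methylbenzoic acid (1) is taken as a catalogue compound, and the diastereomers formed in step 5 are taken to be separable by chromatography.

Step 1
Reactants: 1 4-hydroxy-2-methoxy-6-methylbenzoic acid; 2 benzyl 2-bromopropanoate (racemic)
Product: 3 1-(benzyloxy)-1-oxopropan-2-yl 4-hydroxy-2-methoxy-6-methylbenzoate (racemic)
Conditions: KHCO3, DMF, rt
Reagents that add atoms: none
Why: Bicarbonate deprotonates only the carboxylic acid, and SN2 O-alkylation of the carboxylate by the α-bromo ester is insensitive to the two ortho substituents; the new stereocentre is irrelevant because step 5 destroys it.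

Step 2
Reactants: 3
Product: 4 1-(benzyloxy)-1-oxopropan-2-yl 4-[(tert-butyldimethylsilyl)oxy]-2-methoxy-6-methylbenzoate (racemic)
Conditions: TBSCl, imidazole, DMF, rt
Reagents that add atoms: tert-butyldimethylsilyl chloride, CC(C)(C)[Si](C)(C)Cl
Why: Standard silylation masks the phenol for the acid chloride, ketene and nickel steps and is removable by fluoride at the end.

Step 3
Reactants: 4
Product: 5 2-({4-[(tert-butyldimethylsilyl)oxy]-2-methoxy-6-methylbenzoyl}oxy)propanoic acid (racemic)
Conditions: H2 (1 atm), 10% Pd/C, EtOAc, rt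
Reagents that add atoms: none
Why: Hydrogenolysis cleaves the benzyl ester, the only benzylic C–O bond, and leaves the aryl silyl ether and the hindered aroate untouched.

Step 4
Reactants: 6 (R)-1-phenylethanol; 7 butyl vinyl ether
Product: 8 [(1R)-1-(ethenyloxy)ethyl]benzene
Conditions: Pd(OCOCF3)2 (0.5 mol%), 4,7-diphenyl-1,10-phenanthroline (0.5 mol%), Et3N (cat.), neat 7, 75 °C
Reagents that add atoms: none
Why: Palladium-catalysed transfer vinylation (transetherification) exchanges the alkoxy group of the vinyl ether without touching the C–O bond at the stereocentre, so the (R) configuration is kept.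

Step 5
Reactants: 5; 8
Product: 11 (1S,2R)-1-methyl-4-oxo-2-[(1R)-1-phenylethoxy]cyclobutyl 4-[(tert-butyldimethylsilyl)oxy]-2-methoxy-6-methylbenzoate, via acid chloride 9 (not isolated), via acyloxyketene 10 (not isolated)
Conditions: (COCl)2, DMF (cat.), CH2Cl2, 0 °C to rt, evaporate; then 8 (3 equiv), Et3N (slow addition), toluene, 80 °C
Reagents that add atoms: none
Why: Dehydrochlorination of 9 gives acyloxy(methyl)ketene 10, which undergoes a thermal ketene–enol ether [2+2] cycloaddition with 8 (carbonyl carbon to the terminal CH2, ketene α-carbon to the oxygen-bearing carbon); the substituent that is larger at the ketene carbon (CH3 versus O) is expected to end up cis to the alkoxy group, so that acyloxy and alkoxy are trans, and attack anti to the phenyl group of the (R)-auxiliary in its H-eclipsed conformer should favour the (3R) series, with the other diastereomers removed by chromatography.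

Step 6
Reactants: 11
Product: 12 (1S,2R)-2-hydroxy-1-methyl-4-oxocyclobutyl 4-[(tert-butyldimethylsilyl)oxy]-2-methoxy-6-methylbenzoate
Conditions: H2 (1 atm), Pd(OH)2/C, EtOAc, rt
Reagents that add atoms: none
Why: Hydrogenolysis cleaves the benzylic C–O bond of the auxiliary, not the ring C–O bond, so the (R) carbinol centre is retained, and the trans arrangement blocks acyl migration from the tertiary oxygen.

Step 7
Reactants: 12
Product: 13 (1S,2R)-1-methyl-4-oxo-2-[(triethylsilyl)oxy]cyclobutyl 4-[(tert-butyldimethylsilyl)oxy]-2-methoxy-6-methylbenzoate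
Conditions: TESCl, imidazole, CH2Cl2, 0 °C
Reagents that add atoms: chlorotriethylsilane, CC[Si](Cl)(CC)CC
Why: Mild silylation protects the β-hydroxyl against elimination and against β-hydroxy elimination from alkylnickel intermediates in the next step.

Step 8
Reactants: 14 tert-butyldimethyl(prop-2-yn-1-yloxy)silane; 15 (bromoethynyl)tri(propan-2-yl)silane
Product: 16 tert-butyldimethyl{[5-(triisopropylsilyl)penta-2,4-diyn-1-yl]oxy}silane
Conditions: CuCl (5 mol%), NH2OH·HCl (cat.), n-BuNH2, H2O/Et2O, 0 °C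
Reagents that add atoms: none
Why: Cadiot–Chodkiewicz coupling of the copper acetylide of 14 with bromoalkyne 15 gives the unsymmetrical 1,3-diyne without homocoupling.

Step 9
Reactants: 13; 16
Product: 17 (1S,6R)-3-{[(tert-butyldimethylsilyl)oxy]methyl}-1-methyl-2-oxo-6-[(triethylsilyl)oxy]-4-[(triisopropylsilyl)ethynyl]cyclohex-3-en-1-yl 4-[(tert-butyldimethylsilyl)oxy]-2-methoxy-6-methylbenzoate
Conditions: Ni(cod)2 (10 mol%), PCy3 (20 mol%), 16 (1.5 equiv), toluene, 100 °C
Reagents that add atoms: none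
Why: Zerovalent nickel couples the strained, inductively activated C=O of 13 with the internal alkyne of 16 by oxidative cyclisation to an oxanickelacyclopentene (C(=O)–C(sp2) bond), β-carbon elimination then cleaves the cyclobutane C(O)–CH2 bond with release of ring strain to give a seven-membered nickelacycle, and C(sp3)–C(sp2) reductive elimination forms the CH2–C bond and returns the catalyst. The closest known reaction type is the nickel-catalysed intermolecular insertion of internal alkynes into the acyl–carbon bond of cyclobutanones and 3-azetidinones, a formal [4+2] annulation. The six-membered ring is closed by that reductive elimination from the nickelacycle, not by a polar or pericyclic closure. No stereocentre is formed, and the quaternary and carbinol carbons of 13 take part in no bond that is broken, so they are carried over unchanged. Three selectivities are needed: cleavage on the CH2 side, secured by the fully substituted α-carbon on the other side; bonding of the carbonyl carbon to the CH2OSi-bearing alkyne carbon, secured by the conjugating alkynyl group, which prefers the nickel-bound carbon; and reaction at the internal alkyne only, secured by the bulky triisopropylsilyl cap.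

Step 10
Reactants: 17
Product: 18 (1S,6R)-4-ethynyl-6-hydroxy-3-(hydroxymethyl)-1-methyl-2-oxocyclohex-3-en-1-yl 4-hydroxy-2-methoxy-6-methylbenzoate
Conditions: TBAF, AcOH, THF, 0 °C to rt
Reagents that add atoms: none
Why: Fluoride cleaves the three Si–O bonds and the Si–C(sp) bond, while the acetic acid buffer keeps the primary hydroxyl protonated and so suppresses conjugate addition to the ynenone and vinylogous elimination of the secondary hydroxyl.

Step 11
Reactants: 18; 19 (E)-1-bromoprop-1-ene
Product: 20 (1S,6R)-6-hydroxy-3-(hydroxymethyl)-1-methyl-2-oxo-4-[(3E)-pent-3-en-1-yn-1-yl]cyclohex-3-en-1-yl 4-hydroxy-2-methoxy-6-methylbenzoate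
Conditions: Pd(PPh3)4 (5 mol%), CuI (10 mol%), Et3N, THF, degassed, rt
Reagents that add atoms: none
Why: Sonogashira coupling of the terminal alkyne with the alkenyl bromide proceeds with retention of the E geometry and tolerates free hydroxyl and phenol groups.

Step 12
Reactants: 20
Product: 21 (6R,7S)-6-hydroxy-7-methyl-8-oxo-3-[(1E)-prop-1-en-1-yl]-5,6,7,8-tetrahydro-1H-isochromen-7-yl 4-hydroxy-2-methoxy-6-methylbenzoate
Conditions: Ph3PAuNTf2 (5 mol%), CH2Cl2, rt
Reagents that add atoms: none
Why: Cationic gold activates the alkyne and the primary hydroxyl attacks anti at the distal alkyne carbon (6-endo-dig hydroalkoxylation, as in the cycloisomerisation of 2-alkynylbenzyl alcohols to 1H-isochromenes), because that carbon is the δ-position of the ynenone and carries the cation-stabilising propenyl group; protodeauration gives the 2H-pyran.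

Compound list
1 | 4-hydroxy-2-methoxy-6-methylbenzoic acid | OC(=O)c1c(C)cc(O)cc1OC | starting material
2 | benzyl 2-bromopropanoate (racemic) | CC(Br)C(=O)OCc1ccccc1 | starting material
3 | 1-(benzyloxy)-1-oxopropan-2-yl 4-hydroxy-2-methoxy-6-methylbenzoate (racemic) | CC(OC(=O)c1c(C)cc(O)cc1OC)C(=O)OCc1ccccc1 | intermediate
4 | 1-(benzyloxy)-1-oxopropan-2-yl 4-[(tert-butyldimethylsilyl)oxy]-2-methoxy-6-methylbenzoate (racemic) | CC(OC(=O)c1c(C)cc(O[Si](C)(C)C(C)(C)C)cc1OC)C(=O)OCc1ccccc1 | intermediate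
5 | 2-({4-[(tert-butyldimethylsilyl)oxy]-2-methoxy-6-methylbenzoyl}oxy)propanoic acid (racemic) | CC(OC(=O)c1c(C)cc(O[Si](C)(C)C(C)(C)C)cc1OC)C(O)=O | intermediate
6 | (R)-1-phenylethanol | C[C@@H](O)c1ccccc1 | starting material
7 | butyl vinyl ether | CCCCOC=C | starting material
8 | [(1R)-1-(ethenyloxy)ethyl]benzene | C[C@@H](OC=C)c1ccccc1 | intermediate
9 | 2-({4-[(tert-butyldimethylsilyl)oxy]-2-methoxy-6-methylbenzoyl}oxy)propanoyl chloride | CC(OC(=O)c1c(C)cc(O[Si](C)(C)C(C)(C)C)cc1OC)C(Cl)=O | intermediate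
10 | 1-oxoprop-1-en-2-yl 4-[(tert-butyldimethylsilyl)oxy]-2-methoxy-6-methylbenzoate (acyloxy(methyl)ketene) | CC(OC(=O)c1c(C)cc(O[Si](C)(C)C(C)(C)C)cc1OC)=C=O | intermediate
11 | (1S,2R)-1-methyl-4-oxo-2-[(1R)-1-phenylethoxy]cyclobutyl 4-[(tert-butyldimethylsilyl)oxy]-2-methoxy-6-methylbenzoate | O=C1[C@@](C)(OC(=O)c2c(C)cc(O[Si](C)(C)C(C)(C)C)cc2OC)[C@H](O[C@H](C)c2ccccc2)C1 | intermediate
12 | (1S,2R)-2-hydroxy-1-methyl-4-oxocyclobutyl 4-[(tert-butyldimethylsilyl)oxy]-2-methoxy-6-methylbenzoate | O=C1[C@@](C)(OC(=O)c2c(C)cc(O[Si](C)(C)C(C)(C)C)cc2OC)[C@H](O)C1 | intermediate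
13 | (1S,2R)-1-methyl-4-oxo-2-[(triethylsilyl)oxy]cyclobutyl 4-[(tert-butyldimethylsilyl)oxy]-2-methoxy-6-methylbenzoate | O=C1[C@@](C)(OC(=O)c2c(C)cc(O[Si](C)(C)C(C)(C)C)cc2OC)[C@H](O[Si](CC)(CC)CC)C1 | intermediate
14 | tert-butyldimethyl(prop-2-yn-1-yloxy)silane | C#CCO[Si](C)(C)C(C)(C)C | starting material
15 | (bromoethynyl)tri(propan-2-yl)silane | BrC#C[Si](C(C)C)(C(C)C)C(C)C | starting material
16 | tert-butyldimethyl{[5-(triisopropylsilyl)penta-2,4-diyn-1-yl]oxy}silane | CC(C)[Si](C#CC#CCO[Si](C)(C)C(C)(C)C)(C(C)C)C(C)C | intermediate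
17 | (1S,6R)-3-{[(tert-butyldimethylsilyl)oxy]methyl}-1-methyl-2-oxo-6-[(triethylsilyl)oxy]-4-[(triisopropylsilyl)ethynyl]cyclohex-3-en-1-yl 4-[(tert-butyldimethylsilyl)oxy]-2-methoxy-6-methylbenzoate | CC(C)[Si](C#CC1=C(CO[Si](C)(C)C(C)(C)C)C(=O)[C@@](C)(OC(=O)c2c(C)cc(O[Si](C)(C)C(C)(C)C)cc2OC)[C@H](O[Si](CC)(CC)CC)C1)(C(C)C)C(C)C | intermediate
18 | (1S,6R)-4-ethynyl-6-hydroxy-3-(hydroxymethyl)-1-methyl-2-oxocyclohex-3-en-1-yl 4-hydroxy-2-methoxy-6-methylbenzoate | C#CC1=C(CO)C(=O)[C@@](C)(OC(=O)c2c(C)cc(O)cc2OC)[C@H](O)C1 | intermediate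
19 | (E)-1-bromoprop-1-ene | C/C=C/Br | starting material
20 | (1S,6R)-6-hydroxy-3-(hydroxymethyl)-1-methyl-2-oxo-4-[(3E)-pent-3-en-1-yn-1-yl]cyclohex-3-en-1-yl 4-hydroxy-2-methoxy-6-methylbenzoate | C/C=C/C#CC1=C(CO)C(=O)[C@@](C)(OC(=O)c2c(C)cc(O)cc2OC)[C@H](O)C1 | intermediate
21 | (6R,7S)-6-hydroxy-7-methyl-8-oxo-3-[(1E)-prop-1-en-1-yl]-5,6,7,8-tetrahydro-1H-isochromen-7-yl 4-hydroxy-2-methoxy-6-methylbenzoate | C/C=C/C1=CC2=C(CO1)C(=O)[C@@](C)(OC(=O)c1c(C)cc(O)cc1OC)[C@H](O)C2 | target

Total step count: 12. Longest linear sequence: 10 steps (steps 1, 2, 3, 5, 6, 7, 9, 10, 11, 12).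

Steps most likely to fail

Step 9. Oligomerisation of the conjugated diyne on zerovalent nickel, or oxidative cyclisation at the silyl-capped alkyne, may outrun coupling with the hindered α-quaternary ketone. The fallback changes the two-carbon partner to a 1,3-enyne, the alkyne class with the strongest regiochemical bias in nickel-mediated oxidative cyclisation, and closes the pyran oxidatively. It sets out from 13 and 14 and comes back at 21. Takai olefination of (E)-but-2-enal (CHI3, CrCl2, THF) gives (1E,3E)-1-iodopenta-1,3-diene F1. Sonogashira coupling of F1 with 14 gives tert-butyldimethyl{[(4E,6E)-octa-4,6-dien-2-yn-1-yl]oxy}silane F2. The same nickel-catalysed annulation of 13 with F2 should give the silyl-protected 4-pentadienylcyclohexenone F3, with the alkenyl group on the nickel-bound carbon. TBAF/AcOH then gives the deprotected dienyl alcohol F4. An aerobic Wacker-type oxidative cyclisation (Pd(OCOCF3)2, pyridine, O2, toluene) gives 21: the primary hydroxyl adds to the δ-carbon of the dienone and β-hydride elimination restores the enol ether double bond.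

Step 5. Facial discrimination by the remote auxiliary and cis/trans control may both be low, and dimerisation of the disubstituted ketene may outrun the cycloaddition. The fallback builds the quaternary centre stepwise on a simpler cyclobutanone. It sets out from 8 and 1 and comes back at 11. Methylketene F5 (from propanoyl chloride and Et3N) adds to 8 to give (3R)-2-methyl-3-[(1R)-1-phenylethoxy]cyclobutan-1-one F6 after separation from the (3S) series; C2 is epimerisable and need not be controlled. TMSOTf/Et3N gives the more substituted silyl enol ether F7. Rubottom oxidation (mCPBA, then mild acid) delivers oxygen anti to the C3 alkoxy group and gives (2S,3R)-2-hydroxy-2-methyl-3-[(1R)-1-phenylethoxy]cyclobutan-1-one F8. In parallel, 1 is bis-silylated (TBSCl, imidazole) to the silyl ester F9, the silyl ester is cleaved (K2CO3, MeOH, H2O) to the acid F10, and oxalyl chloride gives the acid chloride F11. Acylation of F8 with F11 (DMAP, Et3N, CH2Cl2, reflux) gives 11.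

Step 10. Under fluoride the freed primary hydroxyl may add to the terminal ynenone, and the secondary hydroxyl may be lost by vinylogous elimination. The fallback keeps the hydroxymethyl group masked as an acetal until after the Sonogashira coupling. It sets out from 13 and 15 and comes back at 20. Cadiot–Chodkiewicz coupling of commercial 2-(prop-2-yn-1-yloxy)oxane with 15 gives 2-{[5-(triisopropylsilyl)penta-2,4-diyn-1-yl]oxy}oxane F12. Nickel-catalysed annulation of 13 with F12 gives the tetrahydropyranyl analogue of 17, F13. TBAF/AcOH removes the three silicon groups but not the acetal and gives the terminal alkyne F14. Sonogashira coupling with 19 gives the enyne F15. PPTS in methanol removes the tetrahydropyranyl group and gives 20.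

Further compounds
F1 | step 9 | (1E,3E)-1-iodopenta-1,3-diene | C/C=C/C=C/I
F2 | step 9 | tert-butyldimethyl{[(4E,6E)-octa-4,6-dien-2-yn-1-yl]oxy}silane | C/C=C/C=C/C#CCO[Si](C)(C)C(C)(C)C
F3 | step 9 | (1S,6R)-3-{[(tert-butyldimethylsilyl)oxy]methyl}-1-methyl-2-oxo-4-[(1E,3E)-penta-1,3-dien-1-yl]-6-[(triethylsilyl)oxy]cyclohex-3-en-1-yl 4-[(tert-butyldimethylsilyl)oxy]-2-methoxy-6-methylbenzoate | C/C=C/C=C/C1=C(CO[Si](C)(C)C(C)(C)C)C(=O)[C@@](C)(OC(=O)c2c(C)cc(O[Si](C)(C)C(C)(C)C)cc2OC)[C@H](O[Si](CC)(CC)CC)C1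
F4 | step 9 | (1S,6R)-6-hydroxy-3-(hydroxymethyl)-1-methyl-2-oxo-4-[(1E,3E)-penta-1,3-dien-1-yl]cyclohex-3-en-1-yl 4-hydroxy-2-methoxy-6-methylbenzoate | C/C=C/C=C/C1=C(CO)C(=O)[C@@](C)(OC(=O)c2c(C)cc(O)cc2OC)[C@H](O)C1
F5 | step 5 | methylketene (prop-1-en-1-one) | CC=C=O
F6 | step 5 | (3R)-2-methyl-3-[(1R)-1-phenylethoxy]cyclobutan-1-one | O=C1C(C)[C@H](O[C@H](C)c2ccccc2)C1
F7 | step 5 | trimethyl({(3R)-2-methyl-3-[(1R)-1-phenylethoxy]cyclobut-1-en-1-yl}oxy)silane | C[Si](C)(C)OC1=C(C)[C@H](O[C@H](C)c2ccccc2)C1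
F8 | step 5 | (2S,3R)-2-hydroxy-2-methyl-3-[(1R)-1-phenylethoxy]cyclobutan-1-one | O=C1[C@@](C)(O)[C@H](O[C@H](C)c2ccccc2)C1
F9 | step 5 | tert-butyldimethylsilyl 4-[(tert-butyldimethylsilyl)oxy]-2-methoxy-6-methylbenzoate | CC(C)(C)[Si](C)(C)OC(=O)c1c(C)cc(O[Si](C)(C)C(C)(C)C)cc1OC
F10 | step 5 | 4-[(tert-butyldimethylsilyl)oxy]-2-methoxy-6-methylbenzoic acid | OC(=O)c1c(C)cc(O[Si](C)(C)C(C)(C)C)cc1OC
F11 | step 5 | 4-[(tert-butyldimethylsilyl)oxy]-2-methoxy-6-methylbenzoyl chloride | ClC(=O)c1c(C)cc(O[Si](C)(C)C(C)(C)C)cc1OC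
F12 | step 10 | 2-{[5-(triisopropylsilyl)penta-2,4-diyn-1-yl]oxy}oxane | CC(C)[Si](C#CC#CCOC1CCCCO1)(C(C)C)C(C)C
F13 | step 10 | (1S,6R)-1-methyl-3-[(oxan-2-yloxy)methyl]-2-oxo-6-[(triethylsilyl)oxy]-4-[(triisopropylsilyl)ethynyl]cyclohex-3-en-1-yl 4-[(tert-butyldimethylsilyl)oxy]-2-methoxy-6-methylbenzoate (mixture at the acetal carbon) | CC(C)[Si](C#CC1=C(COC2CCCCO2)C(=O)[C@@](C)(OC(=O)c2c(C)cc(O[Si](C)(C)C(C)(C)C)cc2OC)[C@H](O[Si](CC)(CC)CC)C1)(C(C)C)C(C)C
F14 | step 10 | (1S,6R)-4-ethynyl-6-hydroxy-1-methyl-3-[(oxan-2-yloxy)methyl]-2-oxocyclohex-3-en-1-yl 4-hydroxy-2-methoxy-6-methylbenzoate (mixture at the acetal carbon) | C#CC1=C(COC2CCCCO2)C(=O)[C@@](C)(OC(=O)c2c(C)cc(O)cc2OC)[C@H](O)C1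
F15 | step 10 | (1S,6R)-6-hydroxy-1-methyl-3-[(oxan-2-yloxy)methyl]-2-oxo-4-[(3E)-pent-3-en-1-yn-1-yl]cyclohex-3-en-1-yl 4-hydroxy-2-methoxy-6-methylbenzoate (mixture at the acetal carbon) | C/C=C/C#CC1=C(COC2CCCCO2)C(=O)[C@@](C)(OC(=O)c2c(C)cc(O)cc2OC)[C@H](O)C1
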